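The route rests on closing the pyran ring at C4–C4a (chroman numbering) of an achiral precursor, an aryl 3-iodopropargyl ether of ring A. Under monovalent gold catalysis the iodoalkyne becomes a gold vinylidene. C4a, the only free carbon ortho to O1 and para to the C7 oxygen, attacks it, so one operation forms the C4–C4a bond, closes the pyran ring and shifts iodine from C4 to C3. That iodide is the handle for Negishi attachment of ring B. Because C4 is a methylene and C3 the sole stereocentre, iridium-catalysed asymmetric hydrogenation of the resulting isoflav-3-ene then sets (3S); hydrogenolysis of two benzyl ethers finishes the route.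

Key step: step 8

Remark on the chemistry: ring A is the benzo ring of the chroman and ring B the aryl group on C3; 2-hydroxy-3,4-dimethoxybenzaldehyde and 2-methoxybenzene-1,3-diol are taken as commercially available, and the target is assigned (3S) from its SMILES.

Step 1
Reactants: 1 2-hydroxy-3,4-dimethoxybenzaldehyde
Product: 2 2-(benzyloxy)-3,4-dimethoxybenzaldehyde
Conditions: BnBr, K2CO3, DMF, 60 °C
Reagents that add atoms: benzyl bromide, BrCc1ccccc1
Why: Williamson O-benzylation of the only acidic site; the aldehyde is inert to carbonate and benzyl bromide.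

Step 2
Reactants: 2 2-(benzyloxy)-3,4-dimethoxybenzaldehyde
Product: 4 2-(benzyloxy)-3,4-dimethoxyphenol, via aryl formate 3 (not isolated)
Conditions: mCPBA, CH2Cl2, 0 °C to rt; then K2CO3 (cat.), MeOH, rt
Reagents that add atoms: mCPBA, OOC(=O)c1cccc(Cl)c1
Why: Baeyer–Villiger (Dakin-type) oxidation, in which the electron-rich aryl group with ortho and para alkoxy donors migrates to oxygen in preference to hydrogen, followed by methanolysis of the formate.

Step 3
Reactants: 4 2-(benzyloxy)-3,4-dimethoxyphenol
Product: 5 2-(benzyloxy)-6-bromo-3,4-dimethoxyphenol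
Conditions: NBS (1.0 equiv), iPr2NH (cat.), CH2Cl2, −20 °C
Reagents that add atoms: N-bromosuccinimide, O=C1CCC(=O)N1Br
Why: Electrophilic aromatic bromination steered by the free phenol, whose para position is blocked by a methoxy group, so C6 (ortho to OH, para to the C3 methoxy) is the only strongly activated site.

Step 4
Reactants: 5 2-(benzyloxy)-6-bromo-3,4-dimethoxyphenol
Product: 6 3-(benzyloxy)-1-bromo-2,4,5-trimethoxybenzene
Conditions: MeI, K2CO3, acetone, reflux
Reagents that add atoms: iodomethane, CI
Why: Williamson O-methylation of the acidic ortho-bromophenol; aryl bromide and benzyl ether are inert.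

Step 5
Reactants: 7 2-methoxybenzene-1,3-diol
Product: 8 3-(benzyloxy)-2-methoxyphenol
Conditions: 7 (2 equiv), BnBr (1 equiv), K2CO3, acetone, reflux
Reagents that add atoms: benzyl bromide, BrCc1ccccc1
Why: Williamson mono-alkylation of a symmetric diol used in excess, which can give only one mono-ether, separable from recovered diol and bis-ether.

Step 6
Reactants: 8 3-(benzyloxy)-2-methoxyphenol
Product: 9 1-(benzyloxy)-2-methoxy-3-(prop-2-yn-1-yloxy)benzene
Conditions: propargyl bromide, K2CO3, DMF, rt
Reagents that add atoms: propargyl bromide, BrCC#C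
Why: Williamson O-propargylation of the phenoxide; carbonate is too weak a base to isomerise the alkyne.

Step 7
Reactants: 9 1-(benzyloxy)-2-methoxy-3-(prop-2-yn-1-yloxy)benzene
Product: 10 1-(benzyloxy)-3-[(3-iodoprop-2-yn-1-yl)oxy]-2-methoxybenzene
Conditions: NIS, AgNO3 (10 mol %), acetone, rt, dark
Reagents that add atoms: N-iodosuccinimide, O=C1CCC(=O)N1I
Why: Silver-catalysed iodination of a terminal alkyne through its silver acetylide, which should react with NIS faster than the arene does in the absence of acid.

Step 8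
Reactants: 10 1-(benzyloxy)-3-[(3-iodoprop-2-yn-1-yl)oxy]-2-methoxybenzene
Product: 11 7-(benzyloxy)-3-iodo-8-methoxy-2H-chromene
Conditions: (IPr)AuNTf2 (5 mol %; IPr = 1,3-bis(2,6-diisopropylphenyl)imidazol-2-ylidene), 1,4-dioxane, 100 °C
Reagents that add atoms: none
Why: The cationic gold fragment binds the iodoalkyne and a 1,2-iodine shift gives a catalyst-bound gold vinylidene whose electrophilic carbon (the future C4) is attacked by C4a of ring A in a Friedel–Crafts manner; rearomatisation and protodeauration release the 3-iodo-2H-chromene. The closest known reaction type is the gold-catalysed cycloisomerisation of aryl 3-iodopropargyl ethers and of 2-(haloethynyl)biaryls by way of halovinylidenes, a formal hydroarylation with 1,2-halogen migration. The pyran ring is closed in a formal 6-endo-dig mode by electrophilic aromatic substitution at C4a. No stereocentre is formed, since C3 stays trigonal and is set later by hydrogenation. The step needs site selectivity on ring A, secured because the second carbon ortho to O1 carries the methoxy group while C4a is activated by the para benzyloxy oxygen, and it needs iodine migration ahead of arene attack, which the strongly donating carbene ligand and the weakly coordinating triflimide counter-ion are chosen to favour.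

Step 9
Reactants: 6 3-(benzyloxy)-1-bromo-2,4,5-trimethoxybenzene; 11 7-(benzyloxy)-3-iodo-8-methoxy-2H-chromene
Product: 14 7-(benzyloxy)-3-[3-(benzyloxy)-2,4,5-trimethoxyphenyl]-8-methoxy-2H-chromene, via aryllithium 12 (not isolated), via arylzinc chloride 13 (not isolated)
Conditions: 6, n-BuLi, THF, −78 °C; ZnCl2, −78 °C to rt; then 11, Pd(PPh3)4 (5 mol %), THF, 50 °C
Reagents that add atoms: none
Why: Bromine–lithium exchange and transmetalation to zinc, then Negishi cross-coupling, in which zerovalent palladium inserts into the alkenyl C–I bond of 11 and couples it with the arylzinc; the ethers are untouched.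

Step 10
Reactants: 14 7-(benzyloxy)-3-[3-(benzyloxy)-2,4,5-trimethoxyphenyl]-8-methoxy-2H-chromene
Product: 15 (3S)-7-(benzyloxy)-3-[3-(benzyloxy)-2,4,5-trimethoxyphenyl]-8-methoxy-3,4-dihydro-2H-chromene
Conditions: [Ir(cod)((R)-tBu-PHOX)]BArF (2 mol %; BArF = tetrakis[3,5-bis(trifluoromethyl)phenyl]borate), H2 (50 bar), CH2Cl2, rt
Reagents that add atoms: none
Why: Iridium-catalysed asymmetric hydrogenation of an unfunctionalised trisubstituted cyclic aryl alkene with a chiral phosphine–oxazoline ligand, a reaction type established for 3-aryl-2H-chromenes; the ligand controls the face of hydrogen delivery to C3 and so sets the stereocentre, and the ligand antipode that gives (3S) is used (the (S)-ligand if the (R)-ligand should give the opposite sense).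

Step 11
Reactants: 15 (3S)-7-(benzyloxy)-3-[3-(benzyloxy)-2,4,5-trimethoxyphenyl]-8-methoxy-3,4-dihydro-2H-chromene
Product: 16 (3S)-3-(3-hydroxy-2,4,5-trimethoxyphenyl)-8-methoxy-3,4-dihydro-2H-chromen-7-ol
Conditions: H2 (1 atm), Pd/C (10 %), EtOAc/MeOH, rt
Reagents that add atoms: none
Why: Hydrogenolysis of both benzyl aryl ethers over palladium on carbon; the chroman C–O bonds are not benzylic C–O bonds and C3 has no acidic hydrogen or leaving group, so the stereocentre should be retained.

Compound list
1 | 2-hydroxy-3,4-dimethoxybenzaldehyde | COc1ccc(C=O)c(O)c1OC | starting material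
2 | 2-(benzyloxy)-3,4-dimethoxybenzaldehyde | COc1ccc(C=O)c(OCc2ccccc2)c1OC | intermediate
3 | 2-(benzyloxy)-3,4-dimethoxyphenyl formate | COc1ccc(OC=O)c(OCc2ccccc2)c1OC | intermediate (not isolated)
4 | 2-(benzyloxy)-3,4-dimethoxyphenol | COc1ccc(O)c(OCc2ccccc2)c1OC | intermediate
5 | 2-(benzyloxy)-6-bromo-3,4-dimethoxyphenol | COc1cc(Br)c(O)c(OCc2ccccc2)c1OC | intermediate
6 | 3-(benzyloxy)-1-bromo-2,4,5-trimethoxybenzene | COc1cc(Br)c(OC)c(OCc2ccccc2)c1OC | intermediate
7 | 2-methoxybenzene-1,3-diol | COc1c(O)cccc1O | starting material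
8 | 3-(benzyloxy)-2-methoxyphenol | COc1c(O)cccc1OCc1ccccc1 | intermediate
9 | 1-(benzyloxy)-2-methoxy-3-(prop-2-yn-1-yloxy)benzene | COc1c(OCC#C)cccc1OCc1ccccc1 | intermediate
10 | 1-(benzyloxy)-3-[(3-iodoprop-2-yn-1-yl)oxy]-2-methoxybenzene | COc1c(OCC#CI)cccc1OCc1ccccc1 | intermediate
11 | 7-(benzyloxy)-3-iodo-8-methoxy-2H-chromene | COc1c(OCc2ccccc2)ccc2C=C(I)COc12 | intermediate
12 | [3-(benzyloxy)-2,4,5-trimethoxyphenyl]lithium | [Li]c1cc(OC)c(OC)c(OCc2ccccc2)c1OC | intermediate (not isolated)
13 | [3-(benzyloxy)-2,4,5-trimethoxyphenyl]zinc chloride | Cl[Zn]c1cc(OC)c(OC)c(OCc2ccccc2)c1OC | intermediate (not isolated)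
14 | 7-(benzyloxy)-3-[3-(benzyloxy)-2,4,5-trimethoxyphenyl]-8-methoxy-2H-chromene | COc1cc(C2=Cc3ccc(OCc4ccccc4)c(OC)c3OC2)c(OC)c(OCc2ccccc2)c1OC | intermediate
15 | (3S)-7-(benzyloxy)-3-[3-(benzyloxy)-2,4,5-trimethoxyphenyl]-8-methoxy-3,4-dihydro-2H-chromene | COc1cc([C@H]2COc3c(ccc(OCc4ccccc4)c3OC)C2)c(OC)c(OCc2ccccc2)c1OC | intermediate
16 | (3S)-3-(3-hydroxy-2,4,5-trimethoxyphenyl)-8-methoxy-3,4-dihydro-2H-chromen-7-ol | COc1cc([C@H]2COc3c(ccc(O)c3OC)C2)c(OC)c(O)c1OC | target

Total step count: 11.
Longest linear sequence: 7 steps (steps 1–4, then 9, 10 and 11; the ring A branch, steps 5–8, then 9, 10 and 11, is equally long).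

Steps most likely to fail

Step 8. The electron-rich arene may attack the gold-bound alkyne before the iodine shift, so that iodine stays on C4 and the handle on C3 is lost; the iodide may also be lost altogether by protodeiodination. The fallback forms the same C4–C4a bond by an acid-mediated cyclodehydration and sets out from 6 and 8. Bromide 6 is lithiated (n-BuLi, THF, −78 °C) and acylated with 2-chloro-N-methoxy-N-methylacetamide to give 1-[3-(benzyloxy)-2,4,5-trimethoxyphenyl]-2-chloroethan-1-one F1. Phenol 8 is alkylated with it (K2CO3, KI cat., acetone, reflux) to give 2-[3-(benzyloxy)-2-methoxyphenoxy]-1-[3-(benzyloxy)-2,4,5-trimethoxyphenyl]ethan-1-one F2. Wittig methoxymethylenation (Ph3P=CHOMe from the phosphonium chloride and KOtBu, THF, 0 °C) gives the enol ether 1-(benzyloxy)-3-({2-[3-(benzyloxy)-2,4,5-trimethoxyphenyl]-3-methoxyprop-2-en-1-yl}oxy)-2-methoxybenzene F3 as an E/Z mixture. TsOH (cat.) in toluene at 80 °C should protonate the enol ether at C3, let C4a attack the oxocarbenium carbon and expel methanol, which delivers 14, where the route is rejoined.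

Step 10. Face discrimination may be poor or the hydrogenation slow, because the 2'-methoxy group crowds the trisubstituted alkene. The fallback sets the stereocentre by dynamic kinetic resolution and sets out from 14. Hydroboration–oxidation (BH3·THF, then NaOH, H2O2) should give racemic trans-7-(benzyloxy)-3-[3-(benzyloxy)-2,4,5-trimethoxyphenyl]-8-methoxychroman-4-ol F4. Oxidation with Dess–Martin periodinane (CH2Cl2, rt) gives the configurationally labile isoflavanone 7-(benzyloxy)-3-[3-(benzyloxy)-2,4,5-trimethoxyphenyl]-8-methoxychroman-4-one F5. Asymmetric transfer hydrogenation under dynamic kinetic resolution (RuCl[(S,S)-TsDPEN](p-cymene) or its antipode, HCO2H/Et3N, EtOAc, 40 °C) should give the cis alcohol (3S,4S)-7-(benzyloxy)-3-[3-(benzyloxy)-2,4,5-trimethoxyphenyl]-8-methoxychroman-4-ol F6. Hydrogenolysis (H2, Pd/C, EtOH/AcOH) then removes the C4 hydroxyl and both benzyl groups and comes back to the route at target 16.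

Step 3. The very electron-rich para-methoxyphenol may be oxidised towards a quinone by NBS, or some bromination may occur at C5. The fallback replaces electrophilic bromination by directed ortho-metalation and sets out from 4. Carbamoylation (ClCONEt2, NaH, THF) gives 2-(benzyloxy)-3,4-dimethoxyphenyl diethylcarbamate F7. Lithiation at the only free ortho position (s-BuLi, TMEDA, THF, −78 °C) and quench with BrCF2CF2Br gives 2-(benzyloxy)-6-bromo-3,4-dimethoxyphenyl diethylcarbamate F8. Cleavage of the carbamate (KOH, EtOH, reflux) returns to the route at 5.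

Further compounds
F1 | step 8 | 1-[3-(benzyloxy)-2,4,5-trimethoxyphenyl]-2-chloroethan-1-one | COc1cc(C(=O)CCl)c(OC)c(OCc2ccccc2)c1OC
F2 | step 8 | 2-[3-(benzyloxy)-2-methoxyphenoxy]-1-[3-(benzyloxy)-2,4,5-trimethoxyphenyl]ethan-1-one | COc1cc(C(=O)COc2cccc(OCc3ccccc3)c2OC)c(OC)c(OCc2ccccc2)c1OC
F3 | step 8 | 1-(benzyloxy)-3-({2-[3-(benzyloxy)-2,4,5-trimethoxyphenyl]-3-methoxyprop-2-en-1-yl}oxy)-2-methoxybenzene (E/Z mixture) | COC=C(COc1cccc(OCc2ccccc2)c1OC)c1cc(OC)c(OC)c(OCc2ccccc2)c1OC
F4 | step 10 | trans-7-(benzyloxy)-3-[3-(benzyloxy)-2,4,5-trimethoxyphenyl]-8-methoxychroman-4-ol (racemic, the 3S,4R enantiomer drawn) | COc1cc([C@H]2COc3c(ccc(OCc4ccccc4)c3OC)[C@@H]2O)c(OC)c(OCc2ccccc2)c1OC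
F5 | step 10 | 7-(benzyloxy)-3-[3-(benzyloxy)-2,4,5-trimethoxyphenyl]-8-methoxychroman-4-one (racemic) | COc1cc(C2COc3c(ccc(OCc4ccccc4)c3OC)C2=O)c(OC)c(OCc2ccccc2)c1OC
F6 | step 10 | (3S,4S)-7-(benzyloxy)-3-[3-(benzyloxy)-2,4,5-trimethoxyphenyl]-8-methoxychroman-4-ol | COc1cc([C@H]2COc3c(ccc(OCc4ccccc4)c3OC)[C@H]2O)c(OC)c(OCc2ccccc2)c1OC
F7 | step 3 | 2-(benzyloxy)-3,4-dimethoxyphenyl diethylcarbamate | CCN(CC)C(=O)Oc1ccc(OC)c(OC)c1OCc1ccccc1
F8 | step 3 | 2-(benzyloxy)-6-bromo-3,4-dimethoxyphenyl diethylcarbamate | CCN(CC)C(=O)Oc1c(Br)cc(OC)c(OC)c1OCc1ccccc1
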